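**Strategy.** Ring A (C1 bears the butyryl group, C3 is the quaternary stereocentre, C5 bears the bridge CH2, C6 is the ring ketone) is cut at C4–C5 and C6–C1. Seen from ring B, the bridge CH2 with ring A C5 and C6 is a 3-arylpropanoyl unit whose carbonyl (C6) can be tied back to the neighbouring ring B phenol oxygen as a dihydrocoumarin lactone. C1–C4, with methyl and prenyl on C3, map onto an enantiopure 2-methyl-2-prenylacetoacetate. In one flask the methyl-ketone enolate of the keto ester opens the lactone by C-acylation, and the derived diketone dianion closes ring A onto the ester, carrying the stereocentre through untouched.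

Key step: step 7

Assumption: for this acyclic substrate the toluene/HMPA variant of the valine-enamine alkylation is taken to deliver the (S) keto ester; if the other face is favoured, the same two steps with tert-butyl D-valinate give the same keto ester.

Step 1
Reactants: 1 methyl 2-methyl-3-oxobutanoate (methyl 2-methylacetoacetate, racemic); 2 tert-butyl L-valinate (free base, liberated from the commercial hydrochloride)
Product: 3 methyl (Z)-3-{[(2S)-1-tert-butoxy-3-methyl-1-oxobutan-2-yl]amino}-2-methylbut-2-enoate
Conditions: BF3·OEt2 (cat.), toluene, reflux, Dean–Stark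
Reagents that add atoms: none
Why: Acid-catalysed condensation of the primary amine with the ketone of the β-keto ester (enamine formation), driven by azeotropic water removal, should give the hydrogen-bonded Z β-enamino ester, which erases the racemic α-centre of 1 and leaves the valine centre untouched.

Step 2
Reactants: 3 valine enamine; 4 prenyl bromide (1-bromo-3-methylbut-2-ene)
Product: 7 methyl (2S)-2-acetyl-2,5-dimethylhex-4-enoate, via lithio-enamine 5 (not isolated), via alkylated imine 6 (not isolated)
Conditions: LiN(iPr)2 (1.2 equiv), toluene, −78 °C; HMPA (3 equiv), 4, −78 → −55 °C; then 10% aq. citric acid, rt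
Reagents that add atoms: water, O
Why: Auxiliary-controlled alkylation of a chiral lithio-enamine (aza-enolate): lithium is held by the enamine nitrogen and both ester carbonyls, HMPA fills its free site on one face, and prenyl bromide attacks carbon from the other face, so the valine centre sets the quaternary (S) centre before mild acid hydrolysis of the imine releases the ketone and the auxiliary.

Step 3
Reactants: 8 2-methylphloroglucinol (2-methylbenzene-1,3,5-triol)
Product: 9 1-(2,4,6-trihydroxy-3-methylphenyl)butan-1-one
Conditions: PrCOCl (1.1 equiv), AlCl3 (4 equiv), CH2Cl2–PhNO2, 0 °C → rt; ice/1 M HCl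
Reagents that add atoms: butyryl chloride, CCCC(=O)Cl
Why: Friedel–Crafts acylation of the very electron-rich triol, whose two unsubstituted ring carbons are equivalent, should give one ketone, and the chelated, deactivated product resists a second acylation.

Step 4
Reactants: 9 1-(2,4,6-trihydroxy-3-methylphenyl)butan-1-one
Product: 10 aspidinol, 1-(2,6-dihydroxy-4-methoxy-3-methylphenyl)butan-1-one
Conditions: Me2SO4 (1.0 equiv), K2CO3 (1.1 equiv), acetone, rt
Reagents that add atoms: dimethyl sulfate, COS(=O)(=O)OC
Why: Williamson O-methylation with one equivalent of reagent should go to the hydroxyl para to the ketone, which is the most acidic and is not held in the hydrogen bond to the carbonyl that deactivates the two ortho hydroxyls.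

Step 5
Reactants: 10 aspidinol; 11 acrylic acid
Product: 12 8-butanoyl-7-hydroxy-5-methoxy-6-methyl-3,4-dihydro-2H-chromen-2-one
Conditions: 11 (3 equiv), CF3SO3H (0.3 equiv), toluene, 90 °C
Reagents that add atoms: none
Why: Brønsted-acid Friedel–Crafts conjugate addition (hydroarylation) of the only free ring carbon, which is ortho or para to all three oxygen donors, to protonated acrylic acid is followed by lactonisation onto the one adjacent free phenol (the other neighbour is the methyl ether), so a single dihydrocoumarin is expected.

Step 6
Reactants: 12 hydroxy dihydrocoumarin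
Product: 13 8-butanoyl-5-methoxy-7-(methoxymethoxy)-6-methyl-3,4-dihydro-2H-chromen-2-one
Conditions: MeOCH2Cl (2 equiv), iPr2NEt (3 equiv), CH2Cl2, 0 °C → reflux
Reagents that add atoms: chloromethyl methyl ether, COCCl
Why: O-alkylation of the single remaining phenol (MOM ether formation) with a non-nucleophilic amine base leaves the aryl lactone intact and removes the only acidic proton that would otherwise quench the enolate of step 7.

Step 7
Reactants: 7 methyl (2S)-2-acetyl-2,5-dimethylhex-4-enoate; 13 MOM-protected dihydrocoumarin
Product: 16 (4S)-2-{[3-butanoyl-2-hydroxy-6-methoxy-4-(methoxymethoxy)-5-methylphenyl]methyl}-3,5-dihydroxy-4-methyl-4-(3-methylbut-2-en-1-yl)cyclohexa-2,5-dien-1-one (ring A enol-trione without the C1 butyryl group; ring B mono-MOM ether), via lithium enolate 14 (not isolated), via diketo ester 15 (not isolated)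
Conditions: 7 (2.1 equiv), LiN(iPr)2 (2.1 equiv), THF, −78 °C; 13 (1.0 equiv), −78 → −40 °C; then LiN(iPr)2 (3.5 equiv), −78 → 0 °C; cold 1 M HCl to pH 2–3 (excess 7 recovered)
Reagents that add atoms: none
Why: LiN(iPr)2 can only deprotonate the acetyl methyl of 7, and the carbon of enolate 14 attacks the aryl lactone carbonyl of 13, whose collapse expels the chelated ring B phenoxide (crossed Claisen C-acylation, the closest known type being enolate acylation by aryl esters and dihydrocoumarins); the acidic 1,3-diketone 15 is at once deprotonated by the second equivalent of 14, which is why two are used. The later charge of amide base removes a proton from the CH2 next to the diketone on the aryl side, and this terminal carbanion of the diketone dianion adds to the methyl ester and expels methoxide, a Dieckmann-type closure known from the cyclisation of 3,5-diketo esters to cyclohexane-1,3,5-triones. Ring A, the only ring formed, closes in the 6-exo-trig mode. No stereocentre is created: the quaternary carbon of 7 has no hydrogen and no bond to it is touched, so its configuration is carried over, and which ring carbonyl it faces is fixed by which carbon (acetyl or ester) it came from. The step needs carbon rather than oxygen acylation at two defined carbons, which the single enolisable methyl of 7 secures for the first bond and the far higher nucleophilicity of the terminal dianion carbon over the enolate oxygens secures for the second. The product stays in the flask as a delocalised polyanion, which guards ring A against retro-Claisen opening by lithium methoxide until the cold acid quench.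

Step 8
Reactants: 16 ring A enol-trione without the C1 butyryl group
Product: 18 (4R)-2-butanoyl-6-{[3-butanoyl-2-(butanoyloxy)-6-methoxy-4-(methoxymethoxy)-5-methylphenyl]methyl}-3,5-dihydroxy-4-methyl-4-(3-methylbut-2-en-1-yl)cyclohexa-2,5-dien-1-one, via enol butyrate 17 (not isolated)
Conditions: PrCOCl (2.5 equiv), Et3N (4 equiv), CH2Cl2, 0 °C; then 4-(dimethylamino)pyridine (0.3 equiv), rt
Reagents that add atoms: butyryl chloride, CCCC(=O)Cl
Why: O-acylation of the ring A vinylogous acid and of the ring B phenol is followed by the 4-(dimethylamino)pyridine-mediated O-to-C acyl migration known for 2-acylcyclohexane-1,3-diones, which delivers butyryl to the only ring A carbon still bearing hydrogen; the stereocentre is not involved, and its descriptor changes from S to R only because the CIP ranking of its two ring neighbours swaps.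

Step 9
Reactants: 18 C-butyryl compound carrying the ring B aryl butyrate and MOM ether
Product: 20 (4R)-2-butanoyl-6-[(3-butanoyl-2,4-dihydroxy-6-methoxy-5-methylphenyl)methyl]-3,5-dihydroxy-4-methyl-4-(3-methylbut-2-en-1-yl)cyclohexa-2,5-dien-1-one (the target CNP0219644.1), via MOM ether 19 (not isolated)
Conditions: K2CO3 (3 equiv), MeOH, 0 °C; then HCl/MeOH (to ca. 1 M), 0 °C → rt
Reagents that add atoms: none
Why: Base-mediated transesterification should remove the activated aryl butyrate (and any residual enol butyrate) without touching the C-acyl groups, which sit in enolised triketone or hydrogen-bonded aryl ketone arrays, and acidifying the same methanol solution cleaves the MOM acetal ortho to the aryl ketone by acid-catalysed acetal exchange under conditions mild enough for the prenyl group.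

**Compound list**

1 | methyl 2-methyl-3-oxobutanoate (racemic) | CC(=O)C(C)C(=O)OC | starting material
2 | tert-butyl L-valinate | CC(C)[C@H](N)C(=O)OC(C)(C)C | starting material
3 | methyl (Z)-3-{[(2S)-1-tert-butoxy-3-methyl-1-oxobutan-2-yl]amino}-2-methylbut-2-enoate | C/C(N[C@@H](C(C)C)C(=O)OC(C)(C)C)=C(\C)C(=O)OC | intermediate
4 | prenyl bromide (1-bromo-3-methylbut-2-ene) | CC(C)=CCBr | starting material
5 | N-lithio derivative of 3 (lithio-enamine) | COC(=O)/C(C)=C(C)\N([Li])[C@@H](C(C)C)C(=O)OC(C)(C)C | intermediate
6 | methyl (2S)-3-{[(2S)-1-tert-butoxy-3-methyl-1-oxobutan-2-yl]imino}-2-methyl-2-(3-methylbut-2-en-1-yl)butanoate | COC(=O)[C@@](C)(CC=C(C)C)C(C)=N[C@@H](C(C)C)C(=O)OC(C)(C)C | intermediate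
7 | methyl (2S)-2-acetyl-2,5-dimethylhex-4-enoate | COC(=O)[C@@](C)(CC=C(C)C)C(C)=O | intermediate
8 | 2-methylphloroglucinol | Cc1c(O)cc(O)cc1O | starting material
9 | 1-(2,4,6-trihydroxy-3-methylphenyl)butan-1-one | CCCC(=O)c1c(O)c(C)c(O)cc1O | intermediate
10 | aspidinol, 1-(2,6-dihydroxy-4-methoxy-3-methylphenyl)butan-1-one | CCCC(=O)c1c(O)c(C)c(OC)cc1O | intermediate
11 | acrylic acid | C=CC(=O)O | starting material
12 | 8-butanoyl-7-hydroxy-5-methoxy-6-methyl-3,4-dihydro-2H-chromen-2-one | CCCC(=O)c1c(O)c(C)c(OC)c2CCC(=O)Oc12 | intermediate
13 | 8-butanoyl-5-methoxy-7-(methoxymethoxy)-6-methyl-3,4-dihydro-2H-chromen-2-one | CCCC(=O)c1c(OCOC)c(C)c(OC)c2CCC(=O)Oc12 | intermediate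
14 | lithium enolate of 7 at the acetyl methyl (S centre retained) | [Li]OC(=C)[C@](C)(CC=C(C)C)C(=O)OC | intermediate
15 | methyl (2S)-7-[3-butanoyl-2-hydroxy-6-methoxy-4-(methoxymethoxy)-5-methylphenyl]-2-methyl-2-(3-methylbut-2-en-1-yl)-3,5-dioxoheptanoate (present as its lithium salts) | COC(=O)[C@@](C)(CC=C(C)C)C(=O)CC(=O)CCc1c(O)c(C(=O)CCC)c(OCOC)c(C)c1OC | intermediate
16 | (4S)-2-{[3-butanoyl-2-hydroxy-6-methoxy-4-(methoxymethoxy)-5-methylphenyl]methyl}-3,5-dihydroxy-4-methyl-4-(3-methylbut-2-en-1-yl)cyclohexa-2,5-dien-1-one (descriptor for the tautomer drawn) | O=C1C=C(O)[C@](C)(CC=C(C)C)C(O)=C1Cc2c(O)c(C(=O)CCC)c(OCOC)c(C)c2OC | intermediate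
17 | bis-O-butyrate of 16: butanoate on the ring A enol oxygen next to the free ring CH and on the ring B phenol, configuration as in 16 (regioisomeric enol esters converge) | CCCC(=O)OC1=CC(=O)C(Cc2c(OC(=O)CCC)c(C(=O)CCC)c(OCOC)c(C)c2OC)=C(O)[C@@]1(C)CC=C(C)C | intermediate
18 | (4R)-2-butanoyl-6-{[3-butanoyl-2-(butanoyloxy)-6-methoxy-4-(methoxymethoxy)-5-methylphenyl]methyl}-3,5-dihydroxy-4-methyl-4-(3-methylbut-2-en-1-yl)cyclohexa-2,5-dien-1-one | CCCC(=O)C1=C(O)[C@](C)(CC=C(C)C)C(O)=C(Cc2c(OC(=O)CCC)c(C(=O)CCC)c(OCOC)c(C)c2OC)C1=O | intermediate
19 | (4R)-2-butanoyl-6-{[3-butanoyl-2-hydroxy-6-methoxy-4-(methoxymethoxy)-5-methylphenyl]methyl}-3,5-dihydroxy-4-methyl-4-(3-methylbut-2-en-1-yl)cyclohexa-2,5-dien-1-one | CCCC(=O)C1=C(O)[C@](C)(CC=C(C)C)C(O)=C(Cc2c(O)c(C(=O)CCC)c(OCOC)c(C)c2OC)C1=O | intermediate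
20 | CNP0219644.1, (4R)-2-butanoyl-6-[(3-butanoyl-2,4-dihydroxy-6-methoxy-5-methylphenyl)methyl]-3,5-dihydroxy-4-methyl-4-(3-methylbut-2-en-1-yl)cyclohexa-2,5-dien-1-one | CCCC(=O)C1=C(O)[C@](C)(CC=C(C)C)C(O)=C(Cc2c(O)c(C(=O)CCC)c(O)c(C)c2OC)C1=O | target

**Totals.** Total step count: 9. Longest linear sequence: 7 steps (8 → 9 → 10 → 12 → 13 → 16 → 18 → 20, steps 3–9).

**Steps most likely to fail**

1. Step 7. Proton transfer from the lactone α-CH2 or the ring B ketone to the enolate may outrun C-acylation. The ring closure may stall at the open chain because the ester sits next to the quaternary carbon. The diketonate oxygen may close onto the ester, or liberated methoxide may open ring A by retro-Claisen cleavage, which would also expose the stereocentre. Fallback, setting out from 13 and returning at 16: the lactone is opened with MeNH(OMe)·HCl/AlMe3 (CH2Cl2, 0 °C → rt) to the N-methoxy-N-methyl amide phenol F1. Its phenol is converted to the lithium salt with LiN(SiMe3)2 (1 equiv), and enolate 14 (1.2 equiv, from 7 and LiN(iPr)2, THF, −78 → 0 °C) is added. The chelated tetrahedral adduct survives until the acid quench, so no diketone is present to consume enolate, and work-up gives 15, now isolated and purified. In a separate operation 15 is cyclised as its polyanion with LiN(iPr)2 (4.5 equiv, THF, −78 → 0 °C) to give 16.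

2. Step 5. Hydroarylation of the acyl-deactivated ring may be slow, letting O-acylation and Friedel–Crafts acylation (chromanone formation), polymerisation of acrylic acid, or acid-induced loss or migration of the butyryl group compete. Fallback, setting out from 10 and returning at 12: Rieche formylation (Cl2CHOMe, TiCl4, CH2Cl2, 0 °C) at the free ring carbon gives 3-butanoyl-2,4-dihydroxy-6-methoxy-5-methylbenzaldehyde F2. Wittig olefination with Ph3P=CHCO2Me in refluxing N,N-diethylaniline gives the methyl cinnamate F3, which lactonises in the flask onto the ortho phenol to 8-butanoyl-7-hydroxy-5-methoxy-6-methyl-2H-chromen-2-one F4. Hydrogenation of the 3,4-double bond (H2, Pd/C, EtOAc, rt) then gives 12.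

3. Step 2. Facial discrimination in the alkylation of the acyclic lithio-enamine may be insufficient, or N-alkylation may compete, and no later step can raise the enantiopurity of 7. Fallback, setting out from 1 and 4 and returning at 7: racemic C-prenylation (K2CO3, acetone, reflux) gives methyl 2-acetyl-2,5-dimethylhex-4-enoate as the racemate F5. This is resolved by preparative chiral supercritical-fluid chromatography on an amylose tris(3,5-dimethylphenylcarbamate) phase, and the (S) enantiomer 7 is collected; its configuration is confirmed by comparison with material from step 2.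

**Further compounds**

F1 | step 7 | 3-[3-butanoyl-2-hydroxy-6-methoxy-4-(methoxymethoxy)-5-methylphenyl]-N-methoxy-N-methylpropanamide | CCCC(=O)c1c(OCOC)c(C)c(OC)c(CCC(=O)N(C)OC)c1O
F2 | step 5 | 3-butanoyl-2,4-dihydroxy-6-methoxy-5-methylbenzaldehyde | CCCC(=O)c1c(O)c(C)c(OC)c(C=O)c1O
F3 | step 5 | methyl (E)-3-(3-butanoyl-2,4-dihydroxy-6-methoxy-5-methylphenyl)prop-2-enoate | CCCC(=O)c1c(O)c(C)c(OC)c(/C=C/C(=O)OC)c1O
F4 | step 5 | 8-butanoyl-7-hydroxy-5-methoxy-6-methyl-2H-chromen-2-one | CCCC(=O)c1c(O)c(C)c(OC)c2C=CC(=O)Oc12
F5 | step 2 | methyl 2-acetyl-2,5-dimethylhex-4-enoate (racemate) | COC(=O)C(C)(CC=C(C)C)C(C)=O
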